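**Plan**
Retrosynthesis: cut the anisoate C–O bond, then the C4–isopropyl bond (back to a cyclopentanone), then the C10–C1 bond of the seven-membered ring, then C8–C9 (cross-coupling), the C7=C8 alkene (back to an alkyne) and C6–C7/C5–C6 (alkynylation, formylation).
Forward: the five-membered ring is bought as 2-bromo-3-methylcyclopent-2-enone, the chain C6–C10 is grown on its α-carbon, and the seven-membered ring is closed last by a SmI2 ketyl–enone reductive cyclisation; isopropyl addition, esterification and ketal hydrolysis finish the route.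
Enabling feature: C1 is the β-carbon of a 2-substituted 3-methylcyclopent-2-enone, so it accepts the nucleophilic ketyl carbon C10 and becomes the methyl-bearing quaternary ring-fusion carbon; the enone carbonyl (C4) later takes the isopropyl group. The Z C7=C8 alkene of the future cycloheptene holds C10 next to C1, and the C9 ketone is masked as a diethyl ketal.
Stereochemistry: C6 comes from a catalytic enantioselective alkynylation; C1, C10 and C5 are set in the ring closure under control of C6 (1,3-allylic strain) and the angular methyl; C4 is set by addition to the ketone anti to the angular methyl.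
Atom numbers used below: C1 = ring-fusion C–CH3, C2/C3 = ring CH2, C4 = C(OH)(i-Pr), C5 = ring-fusion CH, C6 = CH–O(ester), C7=C8(CH3), C9 = C=O, C10 = CH–OH; β = face of the C1 methyl, α = opposite face.

Key step: step 9

**Step 1**
Reactants: 1 2-bromo-3-methylcyclopent-2-en-1-one
Product: 2 6-bromo-7-methyl-1,4-dioxaspiro[4.4]non-6-ene
Conditions: HOCH2CH2OH, p-TsOH (cat.), benzene, reflux, Dean–Stark
Reagents that add atoms: ethylene glycol (OCCO)
Why: Acid-catalysed ketalisation with azeotropic removal of water masks the carbonyl so that the α-bromo enone can act as an α-keto vinyl anion equivalent, the vinylic bromine holding the double bond in place.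

**Step 2**
Reactants: 2 6-bromo-7-methyl-1,4-dioxaspiro[4.4]non-6-ene
Product: 4 7-methyl-1,4-dioxaspiro[4.4]non-6-ene-6-carbaldehyde, via vinyllithium 3 (not isolated)
Conditions: n-BuLi, THF, −78 °C; DMF, −78 → 0 °C; aq. NH4Cl
Reagents that add atoms: N,N-dimethylformamide (CN(C)C=O)
Why: Bromine–lithium exchange gives vinyllithium 3, which DMF formylates (Bouveault aldehyde synthesis) to put C6 on the future C5.

**Step 3**
Reactants: 4 7-methyl-1,4-dioxaspiro[4.4]non-6-ene-6-carbaldehyde; 5 propyne
Product: 6 (S)-1-(7-methyl-1,4-dioxaspiro[4.4]non-6-en-6-yl)but-2-yn-1-ol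
Conditions: Me2Zn (3 equiv), ProPhenol ligand (2,6-bis{[2-(hydroxydiphenylmethyl)pyrrolidin-1-yl]methyl}-4-methylphenol, 20 mol %; the antipode that gives the (S)-carbinol, to be assigned on the first run by Mosher ester analysis), Ph3P=O (40 mol %), toluene, 0 °C
Reagents that add atoms: none
Why: Catalytic enantioselective alkynylation of the aldehyde by the zinc alkynylide inside a dinuclear zinc–ProPhenol complex sets C6 (S), the only stereocentre set by a reagent, and gives the propargylic alcohol needed for step 4.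

**Step 4**
Reactants: 6 (S)-1-(7-methyl-1,4-dioxaspiro[4.4]non-6-en-6-yl)but-2-yn-1-ol
Product: 9 (S,Z)-2-(1-hydroxy-3-iodobut-2-en-1-yl)-3-methylcyclopent-2-en-1-one, via cyclic vinylalanate 7 (not isolated), via iodo ketal 8 (not isolated)
Conditions: NaAlH2(OCH2CH2OCH3)2 (Red-Al), THF, 0 °C → rt; I2, THF, −78 °C; then aq. oxalic acid, CH2Cl2, rt
Reagents that add atoms: iodine (II); water (O)
Why: Hydroxyl-directed trans-hydroalumination of the propargylic alcohol puts aluminium on the distal alkyne carbon (alanate 7), iodinolysis with retention gives the Z γ-iodo allylic alcohol with C6 and iodine cis, and dilute acid then hydrolyses the allylic dioxolane to free the enone.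

**Step 5**
Reactants: 9 (S,Z)-2-(1-hydroxy-3-iodobut-2-en-1-yl)-3-methylcyclopent-2-en-1-one
Product: 10 (S,Z)-2-{1-[(tert-butyldimethylsilyl)oxy]-3-iodobut-2-en-1-yl}-3-methylcyclopent-2-en-1-one
Conditions: TBSOTf, 2,6-lutidine, CH2Cl2, −78 °C
Reagents that add atoms: tert-butyldimethylsilyl trifluoromethanesulfonate (CC(C)(C)[Si](C)(C)OS(=O)(=O)C(F)(F)F)
Why: Silylation of the secondary alcohol with the silyl triflate protects O6 as a bulky, non-ionisable ether that later steers the ring closure.

**Step 6**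
Reactants: 10 (S,Z)-2-{1-[(tert-butyldimethylsilyl)oxy]-3-iodobut-2-en-1-yl}-3-methylcyclopent-2-en-1-one; 11 tributyl(1-ethoxyvinyl)stannane
Product: 12 (S,Z)-2-{1-[(tert-butyldimethylsilyl)oxy]-4-ethoxy-3-methylpenta-2,4-dien-1-yl}-3-methylcyclopent-2-en-1-one
Conditions: Pd2(dba)3 (2.5 mol %), AsPh3 (20 mol %), CuI (10 mol %), NMP, 40 °C
Reagents that add atoms: none
Why: Stille cross-coupling on zerovalent palladium with copper co-catalysis replaces iodine by the C9–C10 unit with retention of alkene geometry, so that C6 and C9 are cis as the ring requires.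

**Step 7**
Reactants: 12 (S,Z)-2-{1-[(tert-butyldimethylsilyl)oxy]-4-ethoxy-3-methylpenta-2,4-dien-1-yl}-3-methylcyclopent-2-en-1-one
Product: 14 (S,Z)-2-{1-[(tert-butyldimethylsilyl)oxy]-4,4-diethoxy-5-hydroxy-3-methylpent-2-en-1-yl}-3-methylcyclopent-2-en-1-one, via alkoxy epoxide 13 (not isolated)
Conditions: dimethyldioxirane (1.05 equiv, acetone), CH2Cl2, −78 °C; then EtOH, PPTS (cat.), −78 → 0 °C
Reagents that add atoms: dimethyldioxirane (CC1(C)OO1); ethanol (CCO)
Why: Epoxidation should be selective for the electron-rich enol ether over the hindered Z trisubstituted alkene and the electron-poor enone, and acid-catalysed ethanolysis of the alkoxy epoxide at the oxocarbenium carbon (Rubottom-type oxidation of an enol ether) gives the α-hydroxy diethyl ketal that masks C9 at the ketone level.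

**Step 8**
Reactants: 14 (S,Z)-2-{1-[(tert-butyldimethylsilyl)oxy]-4,4-diethoxy-5-hydroxy-3-methylpent-2-en-1-yl}-3-methylcyclopent-2-en-1-one
Product: 15 (S,Z)-5-[(tert-butyldimethylsilyl)oxy]-2,2-diethoxy-3-methyl-5-(2-methyl-5-oxocyclopent-1-en-1-yl)pent-3-enal
Conditions: Dess–Martin periodinane, NaHCO3, CH2Cl2, 0 °C → rt
Reagents that add atoms: none
Why: Buffered Dess–Martin oxidation of the primary alcohol gives the non-enolisable α,α-dialkoxy aldehyde without touching the ketal or the silyl ether.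

**Step 9**
Reactants: 15 (S,Z)-5-[(tert-butyldimethylsilyl)oxy]-2,2-diethoxy-3-methyl-5-(2-methyl-5-oxocyclopent-1-en-1-yl)pent-3-enal
Product: 18 (3aS,4R,8S,8aS)-8-[(tert-butyldimethylsilyl)oxy]-5,5-diethoxy-4-hydroxy-3a,6-dimethyl-3,3a,4,5,8,8a-hexahydroazulen-1(2H)-one, via diiodosamarium ketyl 16 (not isolated), via samarium enolate 17 (not isolated)
Conditions: SmI2 (2.5 equiv), t-BuOH (3 equiv), THF (0.005 M, no HMPA), −78 → −20 °C; aq. NH4Cl
Reagents that add atoms: none
Why: Single-electron transfer from SmI2 to the α,α-dialkoxy aldehyde gives the diiodosamarium ketyl 16, whose nucleophilic carbon C10 adds to the β-carbon C1 of the cyclopentenone; a second electron gives the samarium enolate 17, which tert-butanol protonates at C5. The closest known reaction type is the SmI2-mediated ketyl–olefin (aldehyde–enone) reductive cyclisation, including its endo variants that give medium rings. The seven-membered ring closes in the 7-endo-trig mode (both enone carbons C5 and C1 lie in the new ring); the alternative 6-exo attack at the α-carbon C5 is disfavoured by polarity and would leave an unstabilised tertiary radical at C1. C1: 1,3-allylic strain with the C1 methyl holds H-6 in the enone plane, so the chain (C7) and the silyloxy group sit on opposite faces and C10 attacks anti to the silyloxy group; C10: the bulky O–SmI2 group points away from the cyclopentenone, anti to the developing enolate carbon C5, which should give the 10β-alcohol; C5: protonation of 17 on the α face, anti to the angular methyl, should give the trans ring fusion. The step needs ring closure to outrun simple reduction, pinacol coupling or loss of ethoxide from the ketyl: the Z alkene and the sp2 centre C5 hold C10 within reach of C1, and the reaction is run dilute and cold.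

**Step 10**
Reactants: 18 (3aS,4R,8S,8aS)-8-[(tert-butyldimethylsilyl)oxy]-5,5-diethoxy-4-hydroxy-3a,6-dimethyl-3,3a,4,5,8,8a-hexahydroazulen-1(2H)-one; 19 isopropylmagnesium chloride
Product: 20 (1R,3aS,4R,8S,8aS)-8-[(tert-butyldimethylsilyl)oxy]-5,5-diethoxy-3a,6-dimethyl-1-(propan-2-yl)-1,2,3,3a,4,5,8,8a-octahydroazulene-1,4-diol
Conditions: CeCl3 (anhydrous, 4 equiv), 19 (4 equiv), THF, −78 °C; aq. NH4Cl
Reagents that add atoms: none
Why: 1,2-Addition of the weakly basic organocerium reagent to the hindered, enolisable cyclopentanone should suppress enolisation towards C5 and β-elimination of the silyloxy group, and attack on the α face, anti to the angular methyl and the C5–C6 bond, gives the 4β-hydroxy-4α-isopropyl centre.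

**Step 11**
Reactants: 20 (1R,3aS,4R,8S,8aS)-8-[(tert-butyldimethylsilyl)oxy]-5,5-diethoxy-3a,6-dimethyl-1-(propan-2-yl)-1,2,3,3a,4,5,8,8a-octahydroazulene-1,4-diol
Product: 21 (1R,3aS,4R,8S,8aS)-5,5-diethoxy-3a,6-dimethyl-1-(propan-2-yl)-1,2,3,3a,4,5,8,8a-octahydroazulene-1,4,8-triol
Conditions: TBAF, THF, 0 °C → rt
Reagents that add atoms: none
Why: Fluoride-mediated desilylation frees the 6-hydroxyl while the ketal and the other two hydroxyls are untouched.

**Step 12**
Reactants: 21 (1R,3aS,4R,8S,8aS)-5,5-diethoxy-3a,6-dimethyl-1-(propan-2-yl)-1,2,3,3a,4,5,8,8a-octahydroazulene-1,4,8-triol; 22 4-methoxybenzoyl chloride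
Product: 23 (3R,3aS,4S,8R,8aS)-7,7-diethoxy-3,8-dihydroxy-6,8a-dimethyl-3-(propan-2-yl)-1,2,3,3a,4,7,8,8a-octahydroazulen-4-yl 4-methoxybenzoate
Conditions: 22 (1.1 equiv), Et3N, DMAP (cat.), CH2Cl2, 0 °C
Reagents that add atoms: none
Why: DMAP-catalysed acyl transfer (Steglich-type acylation) should take place at the allylic secondary 6-hydroxyl, because the 10-hydroxyl is flanked by the quaternary C1 and the ketal carbon C9 and the 4-hydroxyl is tertiary.

**Step 13**
Reactants: 23 (3R,3aS,4S,8R,8aS)-7,7-diethoxy-3,8-dihydroxy-6,8a-dimethyl-3-(propan-2-yl)-1,2,3,3a,4,7,8,8a-octahydroazulen-4-yl 4-methoxybenzoate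
Product: 24 (3R,3aS,4S,8R,8aS)-3,8-dihydroxy-6,8a-dimethyl-7-oxo-3-(propan-2-yl)-1,2,3,3a,4,7,8,8a-octahydroazulen-4-yl 4-methoxybenzoate
Conditions: PPTS (cat.), acetone/H2O (9:1), 40 °C
Reagents that add atoms: water (O)
Why: Acid-catalysed ketal hydrolysis through the allylic oxocarbenium ion unveils the conjugated C9 ketone under conditions that should spare the allylic ester, the tertiary alcohol and the α-ketol, with the ring holding the alkene geometry.

**Compound list**
1 | 2-bromo-3-methylcyclopent-2-en-1-one | CC1=C(Br)C(=O)CC1 | starting material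
2 | 6-bromo-7-methyl-1,4-dioxaspiro[4.4]non-6-ene | CC1=C(Br)C2(CC1)OCCO2 | intermediate
3 | (7-methyl-1,4-dioxaspiro[4.4]non-6-en-6-yl)lithium | [Li]C1=C(C)CCC12OCCO2 | intermediate (not isolated)
4 | 7-methyl-1,4-dioxaspiro[4.4]non-6-ene-6-carbaldehyde | O=CC1=C(C)CCC12OCCO2 | intermediate
5 | propyne | CC#C | starting material
6 | (S)-1-(7-methyl-1,4-dioxaspiro[4.4]non-6-en-6-yl)but-2-yn-1-ol | CC#C[C@H](O)C1=C(C)CCC12OCCO2 | intermediate
7 | sodium cyclic vinylalanate (five-membered O–Al–C8=C7–C6 ring, two 2-methoxyethoxy groups on aluminium, C6 (S)) | CC1=C[C@@H](C2=C(C)CCC23OCCO3)O[Al-]1(OCCOC)OCCOC.[Na+] | intermediate (not isolated)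
8 | (S,Z)-3-iodo-1-(7-methyl-1,4-dioxaspiro[4.4]non-6-en-6-yl)but-2-en-1-ol | C/C(I)=C/[C@H](O)C1=C(C)CCC12OCCO2 | intermediate (not isolated)
9 | (S,Z)-2-(1-hydroxy-3-iodobut-2-en-1-yl)-3-methylcyclopent-2-en-1-one | C/C(I)=C/[C@H](O)C1=C(C)CCC1=O | intermediate
10 | (S,Z)-2-{1-[(tert-butyldimethylsilyl)oxy]-3-iodobut-2-en-1-yl}-3-methylcyclopent-2-en-1-one | C/C(I)=C/[C@H](O[Si](C)(C)C(C)(C)C)C1=C(C)CCC1=O | intermediate
11 | tributyl(1-ethoxyvinyl)stannane | CCCC[Sn](CCCC)(CCCC)C(=C)OCC | starting material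
12 | (S,Z)-2-{1-[(tert-butyldimethylsilyl)oxy]-4-ethoxy-3-methylpenta-2,4-dien-1-yl}-3-methylcyclopent-2-en-1-one | C=C(OCC)/C(C)=C\[C@H](O[Si](C)(C)C(C)(C)C)C1=C(C)CCC1=O | intermediate
13 | alkoxy epoxide of 12 (2-ethoxyoxirane at C9–C10, either configuration at C9) | CCOC1(CO1)/C(C)=C\[C@H](O[Si](C)(C)C(C)(C)C)C2=C(C)CCC2=O | intermediate (not isolated)
14 | (S,Z)-2-{1-[(tert-butyldimethylsilyl)oxy]-4,4-diethoxy-5-hydroxy-3-methylpent-2-en-1-yl}-3-methylcyclopent-2-en-1-one | CCOC(CO)(OCC)/C(C)=C\[C@H](O[Si](C)(C)C(C)(C)C)C1=C(C)CCC1=O | intermediate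
15 | (S,Z)-5-[(tert-butyldimethylsilyl)oxy]-2,2-diethoxy-3-methyl-5-(2-methyl-5-oxocyclopent-1-en-1-yl)pent-3-enal | CCOC(C=O)(OCC)/C(C)=C\[C@H](O[Si](C)(C)C(C)(C)C)C1=C(C)CCC1=O | intermediate
16 | diiodosamarium ketyl of 15 (radical at C10, O–SmI2) | CCOC([CH]O[Sm](I)I)(OCC)/C(C)=C\[C@H](O[Si](C)(C)C(C)(C)C)C1=C(C)CCC1=O | intermediate (not isolated)
17 | bicyclic bis(diiodosamarium) 10-alkoxide 4-enolate (C4=C5 enolate, C1 and C10 as in 18) | CC(C)(C)[Si](C)(C)O[C@H]1C=C(C)C(OCC)(OCC)[C@H](O[Sm](I)I)[C@@]2(C)CCC(O[Sm](I)I)=C12 | intermediate (not isolated)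
18 | (3aS,4R,8S,8aS)-8-[(tert-butyldimethylsilyl)oxy]-5,5-diethoxy-4-hydroxy-3a,6-dimethyl-3,3a,4,5,8,8a-hexahydroazulen-1(2H)-one (trans-fused; 1β-CH3, 5α-H, 6α-OTBS, 10β-OH) | CC(C)(C)[Si](C)(C)O[C@H]1C=C(C)C(OCC)(OCC)[C@H](O)[C@@]2(C)CCC(=O)[C@H]12 | intermediate
19 | isopropylmagnesium chloride | CC(C)[Mg]Cl | starting material
20 | (1R,3aS,4R,8S,8aS)-8-[(tert-butyldimethylsilyl)oxy]-5,5-diethoxy-3a,6-dimethyl-1-(propan-2-yl)-1,2,3,3a,4,5,8,8a-octahydroazulene-1,4-diol | CC(C)(C)[Si](C)(C)O[C@H]1C=C(C)C(OCC)(OCC)[C@H](O)[C@@]2(C)CC[C@@](O)(C(C)C)[C@H]12 | intermediate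
21 | (1R,3aS,4R,8S,8aS)-5,5-diethoxy-3a,6-dimethyl-1-(propan-2-yl)-1,2,3,3a,4,5,8,8a-octahydroazulene-1,4,8-triol | O[C@H]1C=C(C)C(OCC)(OCC)[C@H](O)[C@@]2(C)CC[C@@](O)(C(C)C)[C@H]12 | intermediate
22 | 4-methoxybenzoyl chloride | COc1ccc(cc1)C(Cl)=O | starting material
23 | (3R,3aS,4S,8R,8aS)-7,7-diethoxy-3,8-dihydroxy-6,8a-dimethyl-3-(propan-2-yl)-1,2,3,3a,4,7,8,8a-octahydroazulen-4-yl 4-methoxybenzoate | COc1ccc(C(=O)O[C@H]2C=C(C)C(OCC)(OCC)[C@H](O)[C@@]3(C)CC[C@@](O)(C(C)C)[C@H]23)cc1 | intermediate
24 | (3R,3aS,4S,8R,8aS)-3,8-dihydroxy-6,8a-dimethyl-7-oxo-3-(propan-2-yl)-1,2,3,3a,4,7,8,8a-octahydroazulen-4-yl 4-methoxybenzoate | COc1ccc(C(=O)O[C@H]2C=C(C)C(=O)[C@H](O)[C@@]3(C)CC[C@@](O)(C(C)C)[C@H]23)cc1 | target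

**Step count and risks**
Total steps: 13. Longest linear sequence: 13 steps, from 1.

Steps most likely to fail:

Step 9. What may go wrong: closure of the seven-membered ring may be slower than further reduction of the ketyl (simple reduction of the aldehyde, expulsion of ethoxide, pinacol dimerisation); C10 may attack the wrong face of C1; protonation of the enolate may give the cis ring fusion. Fallback: a temporary oxygen bridge between O6 and C9 turns the closure into a six-membered chair closure. It sets out from 9. Stille coupling of 9 with 11 under the conditions of step 6 gives the dienyl ether alcohol F1. Dimethyldioxirane at −78 °C epoxidises the enol ether, and the free 6-hydroxyl, held cis by the Z alkene, opens the alkoxy epoxide to the cyclic ethyl ketal F2 (hydroxymethyl cis to the cyclopentenone; the trans isomer is re-equilibrated with PPTS in ethanol). Dess–Martin oxidation gives the aldehyde F3. SmI2 then forms the C10–C1 bond through a chair inside an 8-oxabicyclo[3.2.1]octene to give the bridged ketone F4, in which the C1 methyl is held axial and C5 is protonated on the exo face. Addition of 19 with CeCl3 gives the carbinol F5, and aqueous HCl in THF opens the bridged ketal to the triol enone F6. Acylation with 22 (1.05 equiv, Et3N, DMAP, −20 °C) at the 6-hydroxyl gives 24, where the fallback rejoins the route.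

Step 10. What may go wrong: enolisation of the ketone towards C5 with β-elimination of the silyloxy group, reduction of the ketone by β-hydride transfer from the secondary Grignard reagent, or attack on the β face. Fallback: it sets out from 18. Addition of isopropenylmagnesium bromide with CeCl3 (a smaller sp2 nucleophile without the hydride-transfer pathway) gives the isopropenyl carbinol F7. Hydrogenation of the 1,1-disubstituted alkene with RhCl(PPh3)3 and H2, which should leave the hindered trisubstituted ring alkene, gives 20, where the fallback rejoins the route.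

Step 3. What may go wrong: slow addition to the hindered, fully substituted enal and an enantioselectivity too low for a single-enantiomer route. Fallback: it sets out from 4. Addition of prop-1-ynylmagnesium bromide gives the racemic propargylic alcohol F8, Dess–Martin oxidation gives the ynone F9, and Corey–Bakshi–Shibata reduction (methyl oxazaborolidine, catecholborane, −78 °C; alkynyl as the small group) gives 6, where the fallback rejoins the route.

**Further compounds**
F1 | step 9 | (S,Z)-2-(4-ethoxy-1-hydroxy-3-methylpenta-2,4-dien-1-yl)-3-methylcyclopent-2-en-1-one | C=C(OCC)/C(C)=C\[C@H](O)C1=C(C)CCC1=O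
F2 | step 9 | 2-[(2S,5R)-5-ethoxy-5-(hydroxymethyl)-4-methyl-2,5-dihydrofuran-2-yl]-3-methylcyclopent-2-en-1-one (hydroxymethyl cis to the cyclopentenone) | CCO[C@@]1(CO)O[C@@H](C=C1C)C2=C(C)CCC2=O
F3 | step 9 | (2R,5S)-2-ethoxy-3-methyl-5-(2-methyl-5-oxocyclopent-1-en-1-yl)-2,5-dihydrofuran-2-carbaldehyde | CCO[C@@]1(C=O)O[C@@H](C=C1C)C2=C(C)CCC2=O
F4 | step 9 | bridged ketal ketone: 9-ethoxy-6α,9α-epoxy-10β-hydroxy-1β,8-dimethyl trans-fused hydroazulen-4-one (5α-H; skeleton numbering of the plan) | CCO[C@@]12O[C@@H](C=C1C)[C@H]3C(=O)CC[C@]3(C)[C@H]2O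
F5 | step 9 | bridged ketal carbinol: 9-ethoxy-6α,9α-epoxy-4β,10β-dihydroxy-4α-isopropyl-1β,8-dimethyl trans-fused hydroazulene (5α-H) | CCO[C@@]12O[C@@H](C=C1C)[C@H]3[C@](O)(C(C)C)CC[C@]3(C)[C@H]2O
F6 | step 9 | triol enone: the 6-O-deacyl form of 24 (4β,6α,10β-trihydroxy-9-one) | O[C@H]1C=C(C)C(=O)[C@H](O)[C@@]2(C)CC[C@@](O)(C(C)C)[C@H]12
F7 | step 10 | isopropenyl analogue of 20 (4α-isopropenyl, 4β-OH) | CC(C)(C)[Si](C)(C)O[C@H]1C=C(C)C(OCC)(OCC)[C@H](O)[C@@]2(C)CC[C@@](O)(C(C)=C)[C@H]12
F8 | step 3 | racemic 1-(7-methyl-1,4-dioxaspiro[4.4]non-6-en-6-yl)but-2-yn-1-ol | CC#CC(O)C1=C(C)CCC12OCCO2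
F9 | step 3 | 1-(7-methyl-1,4-dioxaspiro[4.4]non-6-en-6-yl)but-2-yn-1-one | CC#CC(=O)C1=C(C)CCC12OCCO2
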